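The 5,6-dihydro-2H-pyran-2-one ring is split into two three-atom pieces: ring atoms C4–C5–C6 are an (E)-enal at the correct oxidation level, and O1–C2–C3 is an acetic acid unit. The feature exploited is that the oxygen-bearing ring carbon C6 stands β to C4. A formal [3+3] annulation of the enal with diethylphosphonoacetic acid closes the ring in one operation: amine-catalysed oxa-Michael addition of the carboxylate to C6 (O1–C6 bond and C6 stereocentre), then intramolecular Horner–Wadsworth–Emmons olefination of the C4 aldehyde (C3=C4). The precursor is an O-protected (E)-5,7,9-trioxygenated tetracos-2-enal, built from a commercial syn-1,3-diol (statin) building block that supplies C10 and C12, with C8 set by iridium-catalysed allylation.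

Key step: step 7

Remark: atoms are numbered as in the target (lactone O1, C2–C6; side chain C7–C27). The target is all-syn at C6/C8/C10/C12, i.e. (6S)-6-[(2R,4R,6R)-2,4,6-trihydroxyhenicosyl]. Compound 1 and the Grignard solution 3 are assumed to be purchased.

Step 1
Reactants: 1 tert-butyl 2-[(4R,6S)-6-(hydroxymethyl)-2,2-dimethyl-1,3-dioxan-4-yl]acetate
Product: 2 tert-butyl 2-[(4R,6S)-2,2-dimethyl-6-(trifluoromethylsulfonyloxymethyl)-1,3-dioxan-4-yl]acetate
Conditions: Tf2O, pyridine, CH2Cl2, −78 → −20 °C; cold aqueous work-up, used without chromatography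
Reagents that add atoms: trifluoromethanesulfonic anhydride, O=S(=O)(OS(=O)(=O)C(F)(F)F)C(F)(F)F
Why: O-sulfonylation of the only free (primary) hydroxyl at low temperature should give the primary triflate without touching the acetonide, the tert-butyl ester or either stereocentre.

Step 2
Reactants: 2 primary triflate; 3 tetradecylmagnesium chloride
Product: 4 tert-butyl 2-[(4R,6R)-2,2-dimethyl-6-pentadecyl-1,3-dioxan-4-yl]acetate
Conditions: 3 (1.5 equiv), CuBr·SMe2 (10 mol %), THF/Et2O, −40 → 0 °C
Reagents that add atoms: tetradecylmagnesium chloride (3), CCCCCCCCCCCCCC[Mg]Cl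
Why: copper-catalysed SN2 alkylation of a primary alkyl triflate by a Grignard reagent (Kochi-type sp3–sp3 coupling) should outrun addition to the hindered tert-butyl ester at low temperature and completes the C13–C27 chain; no stereocentre is involved.

Step 3
Reactants: 4 tert-butyl ester
Product: 5 2-[(4S,6R)-2,2-dimethyl-6-pentadecyl-1,3-dioxan-4-yl]ethanol
Conditions: LiAlH4, THF, 0 °C → rt
Reagents that add atoms: none
Why: hydride reduction of the ester to the primary alcohol leaves the acetonide untouched and gives the alcohol oxidation level that the next step uses directly.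

Step 4
Reactants: 5 primary alcohol; 6 allyl acetate
Product: 7 (2S)-1-[(4S,6R)-2,2-dimethyl-6-pentadecyl-1,3-dioxan-4-yl]pent-4-en-2-ol
Conditions: 6 (excess), [Ir(cod)Cl]2 (2.5 mol %), (S)-Cl,MeO-BIPHEP (5 mol %), 4-Cl-3-NO2-C6H3CO2H (10 mol %), Cs2CO3 (20 mol %), THF, 100 °C
Reagents that add atoms: allyl acetate (6), C=CCOC(C)=O
Why: Krische iridium-catalysed transfer-hydrogenative carbonyl allylation from the alcohol oxidation level, in which the cyclometallated Ir–(S)-ligand complex dehydrogenates 5 to the aldehyde and should deliver the allyl group to its Si face, setting C8 as the (S)-carbinol (syn to O10) under catalyst control.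

Step 5
Reactants: 7 homoallylic alcohol
Product: 8 tert-butyl-[(2S)-1-[(4R,6R)-2,2-dimethyl-6-pentadecyl-1,3-dioxan-4-yl]pent-4-en-2-yl]oxy-dimethylsilane
Conditions: TBSCl, imidazole, DMF, rt
Reagents that add atoms: tert-butyldimethylsilyl chloride, CC(C)(C)[Si](C)(C)Cl
Why: standard silylation of the secondary alcohol blocks O8 so that it cannot form hemiacetals or add to the enal and the lactone in the later steps.

Step 6
Reactants: 8 homoallylic silyl ether; 9 (E)-but-2-enal (crotonaldehyde)
Product: 10 (2E,5S)-5-(tert-butyldimethylsilyloxy)-6-[(4R,6R)-2,2-dimethyl-6-pentadecyl-1,3-dioxan-4-yl]hex-2-enal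
Conditions: 9 (5 equiv), Hoveyda–Grubbs II (5 mol %), CH2Cl2, 40 °C
Reagents that add atoms: (E)-crotonaldehyde (9), C/C=C/C=O
Why: olefin cross-metathesis of a terminal (type I) alkene with crotonaldehyde should give the thermodynamically favoured (E)-enal with loss of propene, the silyl ether and acetonide being inert to the ruthenium carbene.

Step 7
Reactants: 10 (E)-enal; 11 2-(diethoxyphosphoryl)acetic acid
Product: 13 (6S)-6-[(2R)-2-(tert-butyldimethylsilyloxy)-3-[(4R,6R)-2,2-dimethyl-6-pentadecyl-1,3-dioxan-4-yl]propyl]-5,6-dihydro-2H-pyran-2-one, via phosphonoacetoxy aldehyde 12 (not isolated)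
Conditions: (i) 11 (1.5 equiv), (S)-2-{bis[3,5-bis(trifluoromethyl)phenyl](trimethylsilyloxy)methyl}pyrrolidine (20 mol %), toluene, 0 °C; (ii) LiCl, i-Pr2NEt, MeCN, 0 °C → rt, same flask
Reagents that add atoms: 2-(diethoxyphosphoryl)acetic acid (11), CCOP(=O)(CC(=O)O)OCC
Why: Proposed new method: the secondary amine condenses with enal 10 to an (E)-iminium ion, the carboxylate of 11 adds to its β-carbon to make the O1–C6 bond, and after hydrolysis to aldehyde 12 the tethered phosphonate is deprotonated under Masamune–Roush conditions and olefinates the C4 aldehyde to make C3=C4 with loss of diethyl phosphate. The closest known reaction types are iminium-catalysed oxa-Michael additions of O-nucleophiles (oximes, peroxides) to enals, organocatalytic Michael/intramolecular HWE cascades of phosphonoacetates, and the carboxylate-alkylation/intramolecular HWE route to butenolides; new here is a phosphonoacetic acid carboxylate as the oxa-Michael donor, which turns enal plus acid into a formal [3+3] annulation. The ring closes by 6-exo-trig addition of the phosphonate carbanion (C3) to the C4 aldehyde and syn-elimination through the oxaphosphetane, which within the six-membered ring can only give the (Z)-alkene of the lactone. The one new stereocentre, C6, is set by the catalyst: the diaryl(silyloxy)methyl group of the (S)-pyrrolidine shields one face of the s-trans iminium ion, so oxygen should add to the open face to give 6S (syn to O8), the C8 silyl ether being too remote to override this. The step needs 1,4- rather than 1,2-addition (secured by iminium activation), kinetic control of a reversible oxa-Michael addition (secured by low temperature and immediate irreversible HWE trapping, the phosphonate CH2 being much more acidic than the aldehyde α-CH2 whose deprotonation would expel the acyloxy group), and survival of acetonide and TBS ether under weakly acidic then weakly basic conditions.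

Step 8
Reactants: 13 protected lactone
Product: 14 (6S)-6-[(2R,4R,6R)-2,4,6-trihydroxyhenicosyl]-5,6-dihydro-2H-pyran-2-one (target)
Conditions: 48% aq. HF, MeCN, 0 °C → rt
Reagents that add atoms: none
Why: aqueous HF cleaves the silyl ether and hydrolyses the acetonide in one operation under conditions that α,β-unsaturated δ-lactones tolerate; no stereocentre is touched.

Compound list
1 | tert-butyl 2-[(4R,6S)-6-(hydroxymethyl)-2,2-dimethyl-1,3-dioxan-4-yl]acetate | CC1(C)O[C@H](CO)C[C@H](CC(=O)OC(C)(C)C)O1 | starting material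
2 | tert-butyl 2-[(4R,6S)-2,2-dimethyl-6-(trifluoromethylsulfonyloxymethyl)-1,3-dioxan-4-yl]acetate | CC1(C)O[C@H](COS(=O)(=O)C(F)(F)F)C[C@H](CC(=O)OC(C)(C)C)O1 | intermediate
3 | tetradecylmagnesium chloride | CCCCCCCCCCCCCC[Mg]Cl | starting material
4 | tert-butyl 2-[(4R,6R)-2,2-dimethyl-6-pentadecyl-1,3-dioxan-4-yl]acetate | CC1(C)O[C@H](CCCCCCCCCCCCCCC)C[C@H](CC(=O)OC(C)(C)C)O1 | intermediate
5 | 2-[(4S,6R)-2,2-dimethyl-6-pentadecyl-1,3-dioxan-4-yl]ethanol | CC1(C)O[C@H](CCCCCCCCCCCCCCC)C[C@H](CCO)O1 | intermediate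
6 | allyl acetate | C=CCOC(C)=O | starting material
7 | (2S)-1-[(4S,6R)-2,2-dimethyl-6-pentadecyl-1,3-dioxan-4-yl]pent-4-en-2-ol | CC1(C)O[C@H](CCCCCCCCCCCCCCC)C[C@H](C[C@@H](O)CC=C)O1 | intermediate
8 | tert-butyl-[(2S)-1-[(4R,6R)-2,2-dimethyl-6-pentadecyl-1,3-dioxan-4-yl]pent-4-en-2-yl]oxy-dimethylsilane | CC1(C)O[C@H](CCCCCCCCCCCCCCC)C[C@H](C[C@@H](O[Si](C)(C)C(C)(C)C)CC=C)O1 | intermediate
9 | (E)-but-2-enal (crotonaldehyde) | C/C=C/C=O | starting material
10 | (2E,5S)-5-(tert-butyldimethylsilyloxy)-6-[(4R,6R)-2,2-dimethyl-6-pentadecyl-1,3-dioxan-4-yl]hex-2-enal | CC1(C)O[C@H](CCCCCCCCCCCCCCC)C[C@H](C[C@@H](O[Si](C)(C)C(C)(C)C)C/C=C/C=O)O1 | intermediate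
11 | 2-(diethoxyphosphoryl)acetic acid | CCOP(=O)(CC(=O)O)OCC | starting material
12 | (3R,5R)-5-(tert-butyldimethylsilyloxy)-6-[(4R,6R)-2,2-dimethyl-6-pentadecyl-1,3-dioxan-4-yl]-1-oxohexan-3-yl 2-(diethoxyphosphoryl)acetate | CC1(C)O[C@H](CCCCCCCCCCCCCCC)C[C@H](C[C@@H](O[Si](C)(C)C(C)(C)C)C[C@H](CC=O)OC(=O)CP(=O)(OCC)OCC)O1 | intermediate
13 | (6S)-6-[(2R)-2-(tert-butyldimethylsilyloxy)-3-[(4R,6R)-2,2-dimethyl-6-pentadecyl-1,3-dioxan-4-yl]propyl]-5,6-dihydro-2H-pyran-2-one | CC1(C)O[C@H](CCCCCCCCCCCCCCC)C[C@H](C[C@@H](O[Si](C)(C)C(C)(C)C)C[C@@H]2CC=CC(=O)O2)O1 | intermediate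
14 | (6S)-6-[(2R,4R,6R)-2,4,6-trihydroxyhenicosyl]-5,6-dihydro-2H-pyran-2-one | CCCCCCCCCCCCCCC[C@@H](O)C[C@@H](O)C[C@@H](O)C[C@@H]1CC=CC(=O)O1 | target

Total step count: 8. Longest linear sequence: 8 steps (1 → 14).

Steps most likely to fail

Step 7 (proposed new method). The carboxylate is a weak oxa-Michael donor and the addition is reversible, so conversion may stall. Retro-addition or β-elimination of the acyloxy group during the basic olefination stage would erode the C6 configuration. Dienamine formation from the enal could divert material. The fallback uses only known chemistry, sets out from 8 and returns at 13. Ozonolysis of 8 (O3, CH2Cl2, −78 °C; PPh3) would give (3R)-3-(tert-butyldimethylsilyloxy)-4-[(4R,6R)-2,2-dimethyl-6-pentadecyl-1,3-dioxan-4-yl]butanal F1. Iridium-catalysed allylation at the aldehyde level with the same (S)-ligand catalyst (allyl acetate, 2-propanol, THF, 100 °C) should then give (4S,6S)-6-(tert-butyldimethylsilyloxy)-7-[(4R,6R)-2,2-dimethyl-6-pentadecyl-1,3-dioxan-4-yl]hept-1-en-4-ol F2, so that the C6–O bond and the C6 stereocentre are in place before ring closure. Acylation with acryloyl chloride and Et3N would give the acrylate (4S,6R)-6-(tert-butyldimethylsilyloxy)-7-[(4R,6R)-2,2-dimethyl-6-pentadecyl-1,3-dioxan-4-yl]hept-1-en-4-yl prop-2-enoate F3, and ring-closing metathesis (Grubbs II, CH2Cl2, 40 °C) would close the lactone to 13.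

Step 2. The Grignard reagent may attack or enolise the tert-butyl ester in competition with the copper-catalysed substitution, and the triflate may decompose before it couples. The fallback sets out from 1 and returns at 4, building the chain by carbonyl olefination instead of substitution. Parikh–Doering oxidation of 1 would give tert-butyl 2-[(4R,6S)-6-formyl-2,2-dimethyl-1,3-dioxan-4-yl]acetate F4. Wittig reaction with the ylide from tetradecyltriphenylphosphonium bromide (NaHMDS, THF, −78 °C) would give tert-butyl 2-[(4R,6S)-2,2-dimethyl-6-[(Z)-pentadec-1-enyl]-1,3-dioxan-4-yl]acetate F5, and hydrogenation (H2, Pd/C, EtOAc) would give 4.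

Step 6. The enal partner may deactivate the ruthenium catalyst or oligomerise, 8 may homodimerise, and E-selectivity may be incomplete. The fallback sets out from 8 and returns at 10, avoiding any aldehyde during metathesis and reaching the enal by redox adjustment. Cross-metathesis of 8 with methyl acrylate (Hoveyda–Grubbs II, CH2Cl2, 40 °C) would give methyl (2E,5S)-5-(tert-butyldimethylsilyloxy)-6-[(4R,6R)-2,2-dimethyl-6-pentadecyl-1,3-dioxan-4-yl]hex-2-enoate F6. DIBAL-H reduction (CH2Cl2, −78 °C) would give (2E,5S)-5-(tert-butyldimethylsilyloxy)-6-[(4R,6R)-2,2-dimethyl-6-pentadecyl-1,3-dioxan-4-yl]hex-2-en-1-ol F7, and MnO2 (CH2Cl2, rt) would oxidise it to 10.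

Further compounds
F1 | step 7 | (3R)-3-(tert-butyldimethylsilyloxy)-4-[(4R,6R)-2,2-dimethyl-6-pentadecyl-1,3-dioxan-4-yl]butanal | CC1(C)O[C@H](CCCCCCCCCCCCCCC)C[C@H](C[C@@H](O[Si](C)(C)C(C)(C)C)CC=O)O1
F2 | step 7 | (4S,6S)-6-(tert-butyldimethylsilyloxy)-7-[(4R,6R)-2,2-dimethyl-6-pentadecyl-1,3-dioxan-4-yl]hept-1-en-4-ol | CC1(C)O[C@H](CCCCCCCCCCCCCCC)C[C@H](C[C@@H](O[Si](C)(C)C(C)(C)C)C[C@@H](O)CC=C)O1
F3 | step 7 | (4S,6R)-6-(tert-butyldimethylsilyloxy)-7-[(4R,6R)-2,2-dimethyl-6-pentadecyl-1,3-dioxan-4-yl]hept-1-en-4-yl prop-2-enoate | CC1(C)O[C@H](CCCCCCCCCCCCCCC)C[C@H](C[C@@H](O[Si](C)(C)C(C)(C)C)C[C@@H](OC(=O)C=C)CC=C)O1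
F4 | step 2 | tert-butyl 2-[(4R,6S)-6-formyl-2,2-dimethyl-1,3-dioxan-4-yl]acetate | CC1(C)O[C@H](C=O)C[C@H](CC(=O)OC(C)(C)C)O1
F5 | step 2 | tert-butyl 2-[(4R,6S)-2,2-dimethyl-6-[(Z)-pentadec-1-enyl]-1,3-dioxan-4-yl]acetate | CC1(C)O[C@H](/C=C\CCCCCCCCCCCCC)C[C@H](CC(=O)OC(C)(C)C)O1
F6 | step 6 | methyl (2E,5S)-5-(tert-butyldimethylsilyloxy)-6-[(4R,6R)-2,2-dimethyl-6-pentadecyl-1,3-dioxan-4-yl]hex-2-enoate | CC1(C)O[C@H](CCCCCCCCCCCCCCC)C[C@H](C[C@@H](O[Si](C)(C)C(C)(C)C)C/C=C/C(=O)OC)O1
F7 | step 6 | (2E,5S)-5-(tert-butyldimethylsilyloxy)-6-[(4R,6R)-2,2-dimethyl-6-pentadecyl-1,3-dioxan-4-yl]hex-2-en-1-ol | CC1(C)O[C@H](CCCCCCCCCCCCCCC)C[C@H](C[C@@H](O[Si](C)(C)C(C)(C)C)C/C=C/CO)O1
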